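# Total synthesis proposal for prosogerin D (7-hydroxy-6,3',4',5'-tetramethoxyflavone)

Atom labels (O1, C2 … C8a, C1'–C6') follow flavone numbering throughout. Compound numbers are those of the steps.

## Analysis of the target

Prosogerin D (9) is a flavone. Benzo ring A (C4a, C5, C6, C7, C8, C8a) is fused to the γ-pyranone ring C (O1, C2, C3, C4), and C2 carries the 3,4,5-trimethoxyphenyl ring B. The SMILES holds no stereocentre, no stereogenic double bond and no hindered axis, so 9 is achiral and no configuration has to be set or guarded. Ring A is 1,2,4-trioxygenated: O1 on C8a and the free hydroxyl on C7 lie ortho and para to C4a and are conjugated with the C4 carbonyl group, whereas the methoxy oxygen on C6 is meta to C4a and is not. The sensitive groups are: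

- the acidic 7-OH, a vinylogous carboxylic acid that is also part of an oxidisable guaiacol unit;
- four aryl methyl ethers that strong Lewis acids attack, the crowded 4'-OMe first;
- the electrophilic C2, at which hot aqueous base opens ring C.

The difficulty is economy, not complexity. The neighbouring oxygens on C6 and C7 must be told apart, ring C must be built and the two aryl halves joined, and in so small a target every protecting group or redox correction costs a large part of the route. The feature that invites the chosen move is the sequence O1–C8a–C4a–C4: ring A together with O1 and C4 is a salicylaldehyde in which a formyl hydrogen stands where C3 belongs. In that unit O1 sits where a directing group for the formyl C–H bond must sit and, later, where the nucleophile for the O1–C2 closure must sit, so C4 can serve as a metal-bound acyl nucleophile (polarity reversal) and be joined to C3 delivered as a carbene.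

## Retrosynthetic reasoning

**Disconnection 1, O1–C2 (ring C).** 9 is the anhydro form of the cyclic hemiketal 8, and 8 is the ring tautomer of the open 1,3-diketone 7. This enol ether bond is cut first because its formation poses no selectivity problem. Of the two hydroxyl groups of 7, only the one ortho to the ketone can reach C2 through a six-membered ring, and the dehydration is driven by the aromatic pyranone. Ring C is thereby reduced to an open C4–C3–C2 chain between two arenes.

**Disconnection 2, C3–C4 (key step).** 7 is cut between the methylene carbon C3 and the ring A ketone carbon C4, which gives aldehyde 3 and the aroyl sulfoxonium ylide 6.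

- The usual cut lies on the other side (C2–C3). It leaves a methyl ketone on ring A that must be made separately, and its enolate chemistry suffers from two acidic phenols.
- The C3–C4 cut leaves ring A as an aldehyde that already holds C4 and the full oxygen pattern, and puts C2 and C3 on the ring B half.
- In polar logic this bond would need C4 at the ester level plus a strong base. Here both partners react with reversed polarity: the formyl carbon as an acyl-metal, the ylide carbon as a carbene.
- The forward reaction has to break the formyl C–H bond of 3 in preference to all aryl C–H bonds, take up C3 with loss of the sulfoxide leaving group, and leave the free para hydroxyl alone. A rhodium(III) catalyst directed by the ortho hydroxyl should do this.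
- Since 7 closes to 9 in the same flask, disconnections 1 and 2 are one operation (step 3). It joins the halves, forms C3–C4 and O1–C2, closes ring C and arrives at the final oxidation level without oxidant, strong base or protecting group.

**Disconnection 3, C2–C3 inside 6.** 6 is cut between its carbonyl carbon (later C2) and the ylide carbon (later C3). This leads through salt 5 to the commercial acid chloride 4 and a one-carbon sulfur ylide reagent generated in the flask. The cut is placed here because ring B with C2 can be bought at the right oxidation level, so the carbene precursor costs one step.

**Disconnection 4, two O–CH3 bonds.** 3 is traced through 2 to the cheap aldehyde 1, which carries all three ring A oxygens and the future C4.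

- The formyl group itself tells the ethers apart. The ortho and para ethers are vinylogous esters of the Lewis-acid-activated carbonyl and are cleaved; the meta ether (later 6-OMe) is not.
- The cleavage is placed before the union because the central ether of ring B would not survive the Lewis acid.
- The O6/O7 differentiation is thus obtained without any protecting group.

## Alternatives that were turned down

**Alternative 1:** the textbook route, which also follows the biosynthetic order. It cuts C2–C3 and O1–C2 at the chalcone oxidation level. Claisen–Schmidt condensation of acetophenone A1 with aldehyde A2 gives the 2'-hydroxychalcone A3, and oxidative cyclisation (oxa-Michael addition, then dehydrogenation) gives 9. It was turned down for these reasons: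

- A1 carries one carbon more than 3 and cannot be reached from 1 by a functional group step, so a C-acylation of an electron-rich resorcinol or a two-step homologation comes first.
- In the strongly basic medium A1 is a bis-phenoxide. Its para oxide feeds electron density into the ketone and lowers the acidity of the methyl group, which calls for a mask on O7 and two more steps.
- C2 arrives two electrons too low, so a stoichiometric oxidant must act on a molecule with a guaiacol ring and a trimethoxyphenyl ring. A halogen-based oxidant can then substitute C8 (ortho to both O1 and O7) or C3.
- The closure can branch between the six-membered and the five-membered ring.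
- The route would run to four to six steps, and the key step forms only one C–C bond.

**Alternative 2:** carbonylative three-component annulation. It cuts C4a–C4, C3–C4 and O1–C2, with C4 supplied from the gas phase. Palladium(0) would join iodophenol A4, alkyne A5 and the carbonylation gas to an o-hydroxyaryl ynone, which a secondary amine closes in the 6-endo sense to 9. On paper this forms the most bonds. It was turned down for these reasons:

- A4 needs a regioselective iodination of resorcinol A6, in which the position between the two hydroxyl groups competes. A6 itself comes from an aldehyde by oxidative loss of the formyl carbon, so the carbon that 3 already holds on C4a would be removed only to be put back.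
- Oxidative addition into a C–I bond that lies ortho and para to oxygen donors is slow, and protodeiodination competes.
- Direct, non-carbonylative coupling followed by closure to a benzofuran and 5-exo closure after carbonylation are both open.
- A mask on O7 would probably be needed.
- The risk would sit in three places instead of one, and a toxic gas under pressure is required.

**Alternative 3:** cut of C2–C1', with late attachment of ring B. It relies on palladium(II)-catalysed oxidative C2–H arylation of chromone A7 with boronic acid A8. It was turned down for these reasons:

- Ring C must exist beforehand. A7 needs A1 plus a one-carbon unit and a cyclisation, so the key step only hangs an aryl group on a finished bicycle and solves none of the ring construction.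
- A stoichiometric oxidant has to coexist with the free guaiacol unit.
- C3 is the nucleophilic carbon of the enol ether. Arylation at C2 therefore runs through carbopalladation, after which no syn β-hydrogen is available without epimerisation over a palladium enolate, so protonation at the flavanone level competes.
- The sequence is longer than the chosen one.

Key step: step 3

Assumption (remark on the chemistry): 9 has no stereogenic element, so the request for a single enantiomer is met by the constitution alone. The transient stereocentre of 8 (C2) forms as a racemate and is erased in the same flask.

## Route

Step 1
Reactants: 1 2,4,5-trimethoxybenzaldehyde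
Product: 3 2,4-dihydroxy-5-methoxybenzaldehyde, via 2-hydroxy-4,5-dimethoxybenzaldehyde 2 (not isolated)
Conditions: AlCl3 (5 equiv), CH2Cl2, 0 °C to 40 °C; then ice, 2 M HCl
Reagents that add atoms: none
Why: Lewis acid cleavage of aryl methyl ethers, steered by the carbonyl group: AlCl3 on the formyl oxygen first cleaves the ortho ether through a six-membered chelate (2, held as its aluminium phenoxide) and then the para ether, whose oxygen is the vinylogous ester oxygen of the activated carbonyl and whose phenoxide is the better leaving group for chloride attack at methyl. The 5-OMe group is meta to the formyl group, is not conjugated with it and should stay, which sets the O6/O7 pattern of 9 without a protecting group.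

Step 2
Reactants: 4 3,4,5-trimethoxybenzoyl chloride
Product: 6 2-(dimethyl-oxo-λ6-sulfanylidene)-1-(3,4,5-trimethoxyphenyl)ethan-1-one, via acylsulfoxonium chloride 5 (not isolated)
Conditions: Me3S(O)I (3 equiv), KOtBu (3 equiv), THF, reflux, 2 h; then slow addition of 4 (1 equiv), 0 °C to rt
Reagents that add atoms: trimethylsulfoxonium iodide, C[S+](C)(C)=O.[I-]
Why: Acylation of dimethylsulfoxonium methylide (the Corey–Chaykovsky reagent) by an acid chloride is the standard entry to β-keto sulfoxonium ylides. One equivalent of methylide attacks 4 to give salt 5, a second one deprotonates its doubly activated CH2 group, and the excess of methylide plus slow addition of 4 should keep the stabilised ylide 6 from being acylated again; the aryl ethers are inert.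

Step 3
Reactants: 3 2,4-dihydroxy-5-methoxybenzaldehyde; 6 2-(dimethyl-oxo-λ6-sulfanylidene)-1-(3,4,5-trimethoxyphenyl)ethan-1-one (1.5 equiv)
Product: 9 prosogerin D (7-hydroxy-6-methoxy-2-(3,4,5-trimethoxyphenyl)-4H-chromen-4-one), via 1,3-diketone 7 (not isolated), via 2-hydroxyflavanone 8 (not isolated)
Conditions: [Cp*RhCl2]2 (2.5 mol %), AgSbF6 (10 mol %), CsOAc (25 mol %), PivOH (1 equiv), DCE, 100 °C, N2; then p-TsOH·H2O (20 mol %), 80 °C, same flask
Reagents that add atoms: none
Why: The closest known reaction type is the redox-neutral Cp*Rh(III)-catalysed formyl C–H activation/annulation of salicylaldehydes with aroyl sulfoxonium ylides (carbene-transfer acylation followed by cyclodehydration). The C2 hydroxyl of 3 (future O1) binds the cationic Cp*Rh(III) as a phenoxide and delivers it to the formyl C–H bond by carboxylate-assisted concerted metalation–deprotonation, which gives a five-membered acyl-rhodacycle and turns the future C4 from an electrophile into a metal-bound acyl nucleophile. The ylide carbon of 6 coordinates, DMSO leaves, migratory insertion of the acyl group into the rhodium carbene forms the C3–C4 bond, and protonolysis by PivOH frees 7 and returns the catalyst. Ring C then closes by a favoured 6-exo-trig addition of the same phenol oxygen to the aroyl carbonyl carbon (C2) to give hemiketal 8, and acid-catalysed loss of water gives the aromatic pyranone of 9. No stereocentre survives, since C2 of 8 forms as a racemate without any control element and is flattened in the dehydration. The choice between the two hydroxyl groups is geometric: only the ortho one can reach the formyl C–H bond through a five-membered metallacycle and C2 through a six-membered ring, so the para one (future 7-OH) should stay a spectator whose acidity lies in the range of the carboxylic acid additive that the conditions hold anyway. Self-annulation of 6 through its own ortho C–H bonds and a second, C4=O-directed alkylation of 9 at C5–H should both be slow, because each of these C–H bonds is flanked by a methoxy group. The methyl ethers, the pyranone and the guaiacol unit meet neither oxidant nor strong base nor strong Lewis acid.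

## Compound list

1 | 2,4,5-trimethoxybenzaldehyde | COc1cc(OC)c(C=O)cc1OC | starting material
2 | 2-hydroxy-4,5-dimethoxybenzaldehyde (in the flask as its aluminium phenoxide, not isolated) | COc1cc(O)c(C=O)cc1OC | intermediate
3 | 2,4-dihydroxy-5-methoxybenzaldehyde | COc1cc(C=O)c(O)cc1O | intermediate
4 | 3,4,5-trimethoxybenzoyl chloride | COc1cc(C(=O)Cl)cc(OC)c1OC | starting material
5 | dimethyl[2-oxo-2-(3,4,5-trimethoxyphenyl)ethyl]sulfoxonium chloride (not isolated) | COc1cc(C(=O)C[S+](C)(C)=O)cc(OC)c1OC.[Cl-] | intermediate
6 | 2-(dimethyl-oxo-λ6-sulfanylidene)-1-(3,4,5-trimethoxyphenyl)ethan-1-one | COc1cc(C(=O)C=S(C)(C)=O)cc(OC)c1OC | intermediate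
7 | 1-(2,4-dihydroxy-5-methoxyphenyl)-3-(3,4,5-trimethoxyphenyl)propane-1,3-dione (not isolated) | COc1cc(C(=O)CC(=O)c2cc(OC)c(OC)c(OC)c2)c(O)cc1O | intermediate
8 | 2,7-dihydroxy-6-methoxy-2-(3,4,5-trimethoxyphenyl)chroman-4-one (racemic, not isolated) | COc1cc2c(cc1O)OC(O)(c1cc(OC)c(OC)c(OC)c1)CC2=O | intermediate
9 | prosogerin D, 7-hydroxy-6-methoxy-2-(3,4,5-trimethoxyphenyl)-4H-chromen-4-one (achiral) | COc1cc2c(=O)cc(-c3cc(OC)c(OC)c(OC)c3)oc2cc1O | target

## Step count and risk

Total step count: 3. Longest linear sequence: 2 (1 → 3 → 9, or 4 → 6 → 9). The route is convergent, with one step in each branch before the union.

**Step 3 (key step).** The most likely failure is loss of material through the free para hydroxyl group.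

- That group is acidic enough to protonate the ylide carbon of 6. The resulting phenoxide can then be O-alkylated by the sulfoxonium salt with loss of the sulfoxide, in competition with a C–H rhodation that is slow for so electron-rich an aldehyde.
- Off-cycle binding of rhodium to this phenoxide, decarbonylation of the acyl-rhodium species at 100 °C and thermal self-condensation of the ylide would add to the loss.
- The fallback builds the same C3–C4 bond by ordinary polar addition at a lower oxidation level. It sets out from 3 and comes back at 9.
- 3 is converted with MOMCl/iPr2NEt into 5-methoxy-2,4-bis(methoxymethoxy)benzaldehyde F1.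
- The lithium acetylide of commercial alkyne A5 (n-BuLi, THF, −78 °C) adds to the formyl group to give racemic 1-[5-methoxy-2,4-bis(methoxymethoxy)phenyl]-3-(3,4,5-trimethoxyphenyl)prop-2-yn-1-ol F2.
- MnO2 in CH2Cl2 oxidises it to 1-[5-methoxy-2,4-bis(methoxymethoxy)phenyl]-3-(3,4,5-trimethoxyphenyl)prop-2-yn-1-one F3, and the stereocentre disappears.
- HCl in MeOH removes both acetals to give 1-(2,4-dihydroxy-5-methoxyphenyl)-3-(3,4,5-trimethoxyphenyl)prop-2-yn-1-one F4.
- Et2NH in EtOH at reflux closes ring C in the 6-endo sense through the β-enaminone, which excludes the five-membered closure and gives 9.

**Step 1.** The most likely failure is poor control over the extent of ether cleavage.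

- The second cleavage is slower than the first, because the ring then carries an aluminium phenoxide, so the reaction may stall at the stage of 2.
- Forcing conditions invite loss of the third methyl group once aluminium bridges the oxygens on C4 and C5 in the manner of a catecholate.
- The fallback reverses the logic: it removes all three methyl groups and puts one back. It sets out from 1 and comes back at 3.
- BBr3 (excess, CH2Cl2, −78 °C to rt) gives 2,4,5-trihydroxybenzaldehyde F5.
- Its trianion (NaH, 3.1 equiv, DMSO, argon) is treated with MeI (1.0 equiv). The 5-oxide is the only one of the three that is not delocalised into the formyl group and is therefore the most nucleophilic, as in the known meta-selective monoalkylation of catechol aldehyde dianions, so 3 should result.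

**Step 2.** The most likely failure is a second acylation of the product ylide, at carbon or at the enolate oxygen, by the very reactive acid chloride.

- Hydrolysis of the acid chloride by moisture brought in with the hygroscopic sulfoxonium salt is a second loss.
- The fallback changes the class of acyl donor. It sets out from 4 and comes back at 6.
- 4 is treated with 4-nitrophenol and Et3N in CH2Cl2 to give crystalline 4-nitrophenyl 3,4,5-trimethoxybenzoate F6.
- This active ester is still attacked by dimethylsulfoxonium methylide (THF, rt to reflux) but is too weak an electrophile for the stabilised ylide, so monoacylation to 6 should be clean.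

## Further compounds

F1 | step 3 | 5-methoxy-2,4-bis(methoxymethoxy)benzaldehyde | COCOc1cc(OCOC)c(OC)cc1C=O
F2 | step 3 | 1-[5-methoxy-2,4-bis(methoxymethoxy)phenyl]-3-(3,4,5-trimethoxyphenyl)prop-2-yn-1-ol (racemic) | COCOc1cc(OCOC)c(OC)cc1C(O)C#Cc1cc(OC)c(OC)c(OC)c1
F3 | step 3 | 1-[5-methoxy-2,4-bis(methoxymethoxy)phenyl]-3-(3,4,5-trimethoxyphenyl)prop-2-yn-1-one | COCOc1cc(OCOC)c(OC)cc1C(=O)C#Cc1cc(OC)c(OC)c(OC)c1
F4 | step 3 | 1-(2,4-dihydroxy-5-methoxyphenyl)-3-(3,4,5-trimethoxyphenyl)prop-2-yn-1-one | COc1cc(C(=O)C#Cc2cc(OC)c(OC)c(OC)c2)c(O)cc1O
F5 | step 1 | 2,4,5-trihydroxybenzaldehyde | O=Cc1cc(O)c(O)cc1O
F6 | step 2 | 4-nitrophenyl 3,4,5-trimethoxybenzoate | COc1cc(C(=O)Oc2ccc([N+](=O)[O-])cc2)cc(OC)c1OC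
A1 | alternative 1 | 1-(2,4-dihydroxy-5-methoxyphenyl)ethan-1-one | CC(=O)c1cc(OC)c(O)cc1O
A2 | alternative 1 | 3,4,5-trimethoxybenzaldehyde | COc1cc(C=O)cc(OC)c1OC
A3 | alternative 1 | (E)-1-(2,4-dihydroxy-5-methoxyphenyl)-3-(3,4,5-trimethoxyphenyl)prop-2-en-1-one | COc1cc(C(=O)/C=C/c2cc(OC)c(OC)c(OC)c2)c(O)cc1O
A4 | alternative 2 | 4-iodo-6-methoxybenzene-1,3-diol | COc1cc(I)c(O)cc1O
A5 | alternative 2 | 5-ethynyl-1,2,3-trimethoxybenzene | C#Cc1cc(OC)c(OC)c(OC)c1
A6 | alternative 2 | 4-methoxybenzene-1,3-diol | COc1ccc(O)cc1O
A7 | alternative 3 | 7-hydroxy-6-methoxy-4H-chromen-4-one | COc1cc2c(=O)ccoc2cc1O
A8 | alternative 3 | 3,4,5-trimethoxyphenylboronic acid | COc1cc(B(O)O)cc(OC)c1OC
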